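**Retrosynthetic overview**
1. Target ⇐ olefin cross-metathesis: the prenyl group is traced back to an allyl group, so no acid-labile trisubstituted alkene is present earlier.
2. 3-Allyl chalcone ⇐ hydroxide ring-opening (O1–C2) of a 7-hydroxyflavylium salt, which lets unprotected 2,4-dihydroxybenzaldehyde be used.
3. Flavylium salt ⇐ one flask, two ring closures: chiral-acid ortho-quinone-methide [4+2] of 2',4'-dihydroxy-6'-methoxyacetophenone, formaldehyde and 5-methylhexa-1,4-diene (C4–C3 and O1–C2 of the dihydropyran, sets C3), then acid condensation with the aldehyde (pyrylium C=C and C–O).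
4. Diene ⇐ allyl bromide + 2-methylprop-1-enyl Grignard reagent.
5. Ring order: rings A and B are bought; the dihydropyran ring forms first and the benzopyrylium ring second in the same operation; the benzopyrylium ring is opened again in the next step.

Assumption: the sense of induction of the new asymmetric step cannot be known beforehand; the (R)-acid is written, and the (S)-acid is used instead if the first run gives the (3R)-chroman.

**Step 1**
Reactants: 1 allyl bromide (3-bromoprop-1-ene); 2 2-methylprop-1-enylmagnesium bromide (0.5 M in THF)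
Product: 3 5-methylhexa-1,4-diene
Conditions: Li2CuCl4 (2 mol%), THF, −20 °C to rt, 3 h; aq NH4Cl, pentane, water washes, fractional distillation
Reagents that add atoms: none
Why: Copper-catalysed alkenyl Grignard–allyl halide cross-coupling (Kochi type); allyl bromide is symmetric, so alpha and gamma attack give the same skipped diene, and no stereocenter is formed.

**Step 2**
Reactants: 4 1-(2,4-dihydroxy-6-methoxyphenyl)ethan-1-one; 3 5-methylhexa-1,4-diene (3 equiv); 5 2,4-dihydroxybenzaldehyde (1.1 equiv, added in part b)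
Product: 8 7-hydroxy-2-[(3S)-5-hydroxy-7-methoxy-2,2-dimethyl-3-(prop-2-en-1-yl)-3,4-dihydro-2H-chromen-6-yl]chromenylium chloride, via ortho-quinone methide 6 (not isolated), via allyl chroman ketone 7 (not isolated)
Conditions: a) (CH2O)n (1.0 equiv), (R)-N-triflyl phosphoramide of 3,3'-bis(2,4,6-triisopropylphenyl)-1,1'-bi-2-naphthol (C51H57F3NO5PS, 10 mol%), 1,2-dichloroethane, 40 °C, 48 h; b) evaporate volatiles, then 5, HCl (4 M in 1,4-dioxane, 10 equiv), EtOAc, 0 °C to rt, 24 h; Et2O, filter the salt
Reagents that add atoms: paraformaldehyde (as formaldehyde), C=O; hydrogen chloride, Cl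
Why: Proposed new method: the chiral acid turns the hydroxymethyl phenol formed at C3 of 4 (the carbon flanked by both hydroxyls) into ortho-quinone methide 6 held as a hydrogen-bonded ion pair; its methylene carbon adds to the CH end of the more nucleophilic trisubstituted alkene of 3 on the face left open by the triisopropylphenyl walls, which sets C3 as (S), and the tertiary cation is closed by the non-chelated 4-oxygen (inverse-demand hetero-Diels–Alder; closest known reactions are chiral phosphoric acid-catalysed [4+2] cycloadditions of ortho-quinone methides with styrenes and the thermal phenol–formaldehyde–alkene chroman synthesis); the acid aldol condensation of the acetyl group of 7 with 5 then closes the benzopyrylium ring (flavylium salt synthesis), which drives the condensation without protecting groups, leaves the terminal alkene alone, and lets 8 be collected by precipitation.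

**Step 3**
Reactants: 8 flavylium chloride (from step 2)
Product: 11 (2E)-3-(2,4-dihydroxyphenyl)-1-[(3S)-5-hydroxy-7-methoxy-2,2-dimethyl-3-(prop-2-en-1-yl)-3,4-dihydro-2H-chromen-6-yl]prop-2-en-1-one, via chromenol hemiketal 9 (not isolated), via cis-chalcone 10 (not isolated)
Conditions: NaOH (0.5 M, 6 equiv), MeOH/H2O, Ar, dark, 0 °C to rt, 1 h; AcOH to pH 5; EtOAc; SiO2
Reagents that add atoms: sodium hydroxide, [Na+].[OH-]
Why: Flavylium–chalcone ring opening: hydroxide adds to C2 of the cation to give hemiketal 9, ring–chain tautomerism gives cis-chalcone 10, and the phenolate isomerises to the thermodynamically preferred trans-chalcone, which is stable at pH 5; 2'-hydroxy-4',6'-dialkoxychalcones of this type tolerate aqueous alkali as their phenolates, and the C3 stereocenter is not touched.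

**Step 4**
Reactants: 11 3-allyl chalcone (from step 3)
Product: 12 (2E)-3-(2,4-dihydroxyphenyl)-1-[(3S)-5-hydroxy-7-methoxy-2,2-dimethyl-3-(3-methylbut-2-en-1-yl)-3,4-dihydro-2H-chromen-6-yl]prop-2-en-1-one (target)
Conditions: 2-methylbut-2-ene (30 equiv), second-generation Hoveyda–Grubbs catalyst RuCl2(H2IMes)(=CH-C6H4-2-O-iPr) (H2IMes = 1,3-dimesitylimidazolidin-2-ylidene, 5 mol%), CH2Cl2, 40 °C, 12 h, dark
Reagents that add atoms: 2-methylbut-2-ene, CC=C(C)C
Why: Olefin cross-metathesis of the terminal allyl group with 2-methylbut-2-ene installs the isopropylidene end and releases propene, while the electron-poor conjugated enone, the free phenols and the remote stereocenter are unaffected.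

**Compound list**
1 | allyl bromide (3-bromoprop-1-ene) | C=CCBr | starting material
2 | 2-methylprop-1-enylmagnesium bromide | CC(C)=C[Mg]Br | starting material
3 | 5-methylhexa-1,4-diene | C=CCC=C(C)C | intermediate
4 | 1-(2,4-dihydroxy-6-methoxyphenyl)ethan-1-one | CC(=O)c1c(O)cc(O)cc1OC | starting material
5 | 2,4-dihydroxybenzaldehyde | O=Cc1ccc(O)cc1O | starting material
6 | 4-acetyl-5-hydroxy-3-methoxy-6-methylidenecyclohexa-2,4-dien-1-one (ortho-quinone methide) | C=C1C(=O)C=C(OC)C(C(C)=O)=C1O | intermediate (not isolated)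
7 | 1-[(3S)-5-hydroxy-7-methoxy-2,2-dimethyl-3-(prop-2-en-1-yl)-3,4-dihydro-2H-chromen-6-yl]ethan-1-one | COc1cc2c(c(O)c1C(C)=O)C[C@H](CC=C)C(C)(C)O2 | intermediate (not isolated)
8 | 7-hydroxy-2-[(3S)-5-hydroxy-7-methoxy-2,2-dimethyl-3-(prop-2-en-1-yl)-3,4-dihydro-2H-chromen-6-yl]chromenylium chloride | COc1cc2c(c(O)c1-c1ccc3ccc(O)cc3[o+]1)C[C@H](CC=C)C(C)(C)O2.[Cl-] | intermediate
9 | 2-[(3S)-5-hydroxy-7-methoxy-2,2-dimethyl-3-(prop-2-en-1-yl)-3,4-dihydro-2H-chromen-6-yl]-2H-chromene-2,7-diol (both C2 epimers) | COc1cc2c(c(O)c1C1(O)C=Cc3ccc(O)cc3O1)C[C@H](CC=C)C(C)(C)O2 | intermediate (not isolated)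
10 | (2Z)-3-(2,4-dihydroxyphenyl)-1-[(3S)-5-hydroxy-7-methoxy-2,2-dimethyl-3-(prop-2-en-1-yl)-3,4-dihydro-2H-chromen-6-yl]prop-2-en-1-one | COc1cc2c(c(O)c1C(=O)/C=C\c1ccc(O)cc1O)C[C@H](CC=C)C(C)(C)O2 | intermediate (not isolated)
11 | (2E)-3-(2,4-dihydroxyphenyl)-1-[(3S)-5-hydroxy-7-methoxy-2,2-dimethyl-3-(prop-2-en-1-yl)-3,4-dihydro-2H-chromen-6-yl]prop-2-en-1-one | COc1cc2c(c(O)c1C(=O)/C=C/c1ccc(O)cc1O)C[C@H](CC=C)C(C)(C)O2 | intermediate
12 | (2E)-3-(2,4-dihydroxyphenyl)-1-[(3S)-5-hydroxy-7-methoxy-2,2-dimethyl-3-(3-methylbut-2-en-1-yl)-3,4-dihydro-2H-chromen-6-yl]prop-2-en-1-one | COc1cc2c(c(O)c1C(=O)/C=C/c1ccc(O)cc1O)C[C@H](CC=C(C)C)C(C)(C)O2 | target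

**Totals**
Total steps: 4. Longest linear sequence: 4 (1 → 3 → 8 → 11 → 12).

**Steps most likely to fail**

Step 2. The acid-catalysed annulation is unprecedented for an unactivated alkene. It may give low ee, attack C5 instead of C3 of 4, or lose the quinone methide to a methylene-bridged dimer of 4, and the crude chroman is carried straight into the HCl condensation. The fallback sets out from 4 and 3 and comes back at 7. The same phenol–formaldehyde–alkene annulation is run without chiral acid (paraformaldehyde, NaOAc, AcOH, 80 °C) to give racemic chroman ketone F1, which is purified on silica to remove any regioisomer. The enantiomers are then separated by preparative supercritical-fluid chromatography on amylose tris(3,5-dimethylphenylcarbamate) with CO2/MeOH. The (3S)-enantiomer is 7, now isolated, and part b of step 2 (5, HCl) is run on it as a separate step.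

Step 3. In base the 5-hydroxy group can add to the enone to give a flavanone, or the cis to trans isomerisation can stall so that the salt re-forms on acidification. The fallback sets out from 7 (isolated by stopping step 2 after part a) and comes back at 11. Aldehyde 5 is protected with MOMCl and i-Pr2NEt in CH2Cl2 to give 2,4-bis(methoxymethoxy)benzaldehyde F2. Claisen–Schmidt condensation of F2 with 7 (KOH, EtOH/H2O, rt) gives bis-MOM allyl chalcone F3. HCl (3 M aq) in MeOH at rt removes both MOM groups and gives 11, so the flavylium salt is bypassed.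

Step 4. The ruthenium carbene may be sequestered by the chelating polyphenolic 2-hydroxychalcone, or conversion may stop early. The fallback sets out from 4 and comes back at 12; the prenyl group is carried from the start and strong acid is avoided. Prenyl bromide and 2 are coupled as in step 1 to give 2,6-dimethylhepta-2,5-diene F4, which replaces 3 in part a of step 2. The product, prenyl chroman ketone F5, is isolated without the HCl stage. Base aldol condensation with 2,4-bis(methoxymethoxy)benzaldehyde F2, made from 5 with MOMCl and i-Pr2NEt as above, gives bis-MOM prenyl chalcone F6 (KOH, EtOH/H2O, rt). Brief treatment with HCl (3 M aq) in MeOH at rt gives 12.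

**Further compounds**
F1 | step 2 | racemic 1-[5-hydroxy-7-methoxy-2,2-dimethyl-3-(prop-2-en-1-yl)-3,4-dihydro-2H-chromen-6-yl]ethan-1-one | COc1cc2c(c(O)c1C(C)=O)CC(CC=C)C(C)(C)O2
F2 | step 3 | 2,4-bis(methoxymethoxy)benzaldehyde | COCOc1ccc(C=O)c(OCOC)c1
F3 | step 3 | (2E)-3-[2,4-bis(methoxymethoxy)phenyl]-1-[(3S)-5-hydroxy-7-methoxy-2,2-dimethyl-3-(prop-2-en-1-yl)-3,4-dihydro-2H-chromen-6-yl]prop-2-en-1-one | COc1cc2c(c(O)c1C(=O)/C=C/c1ccc(OCOC)cc1OCOC)C[C@H](CC=C)C(C)(C)O2
F4 | step 4 | 2,6-dimethylhepta-2,5-diene | CC(C)=CCC=C(C)C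
F5 | step 4 | 1-[(3S)-5-hydroxy-7-methoxy-2,2-dimethyl-3-(3-methylbut-2-en-1-yl)-3,4-dihydro-2H-chromen-6-yl]ethan-1-one | COc1cc2c(c(O)c1C(C)=O)C[C@H](CC=C(C)C)C(C)(C)O2
F6 | step 4 | (2E)-3-[2,4-bis(methoxymethoxy)phenyl]-1-[(3S)-5-hydroxy-7-methoxy-2,2-dimethyl-3-(3-methylbut-2-en-1-yl)-3,4-dihydro-2H-chromen-6-yl]prop-2-en-1-one | COc1cc2c(c(O)c1C(=O)/C=C/c1ccc(OCOC)cc1OCOC)C[C@H](CC=C(C)C)C(C)(C)O2
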